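The ratio I would hold on to for your flask is free monomer charged to initiator charged, c(free monomer) / c(initiator) = 0.050 M / 0.10 mM = 500. I call it the load: monomer units charged per chain, if each initiator begins one chain.

- eta: free monomer 0.10 M (fed, over 8.0 s); initiator 0.10 mM; run made earlier
- flask: free monomer 0.050 M (fed, over 8.0 s); initiator 0.10 mM; time 2.5 min

eta run (percent of the free monomer charged)

| time / s | monomer in chains / % | free monomer / % |
|---|---|---|
| 10.0 | 3.6 | 96.5 |
| 20.0 | 10.2 | 89.4 |
| 30.0 | 17.0 | 83.3 |

(standard deviation of a reading: 0.5 percentage points)

- the average divides the monomer in chains by the number of chains begun, living and dead together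
- the analysis behind the earlier runs scatters by 0.5 percentage points, standard deviation
- the earlier runs do not show the number of chains; that part of a forecast is a guess

- average number of monomer units in a chain (chains begun, living or dead) at 2.5 min
- part of the free monomer that has reacted at 2.5 min

You asked for a quick number, and your hunch is that this flask follows the eta run. I take that up, since the initiator charge is the same. In the eta run, free monomer falls from 96.5% at 10.0 s to 83.3% at 30.0 s, and my forecast carries that decay on to 65% reacted (range 52% to 76%). The average then comes from the load, and this part is a guess, “Assuming all initiator begins chains”:

average = load × reacted share = 500 × 65% = 325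

So I say 325, within 250 to 460.

The flask gives 277 and 54.1%, both below the forecast.

    free monomer + initiator → living end + monomer in chains (k = 6.10 M⁻¹ s⁻¹)
    free monomer + living end → monomer in chains + living end, rate k2*[living end]*[free monomer] (k = 90.0 M⁻¹ s⁻¹)
    monomer in chains + living end → free monomer + living end, rate k3*[living end] as long as [monomer in chains] is above zero (k = 1.10 s⁻¹)
    free monomer + initiator → spent initiator (k = 0.140 M⁻¹ s⁻¹)

The load times 54.1% is 270, against 277. That small gap lies in the chains begun: living end stands at 9.78 × 10⁻⁵ M at 2.50 min, less than the 0.10 mM of initiator charged, and the same share over that living end gives 277. The forecast and the flask part mainly on the reacted share, 65% against 54.1%. In this flask, initiator stands at 28.9% of its charge at 0.133 min and 0% at 1.25 min, which makes it the limiting reagent. From then on, 9.78 × 10⁻⁵ M of living end carries free monomer into chains while monomer in chains also returns to free monomer. Free monomer is 45.9% at 2.50 min and 24.4% at 25.0 min, where the average is 386, below the load.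

A neighbouring flask with 0.085 M of free monomer has a load of 850, and its reacted share of 61.5% makes 523. The computed average there is 535.

The readings were computed on assumed constants, noise included.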